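Assumption: rings are lettered A to G along the SMILES string, and each ring is numbered from the carbon whose ether oxygen points toward ring A (ring A from its single ether carbon); on this basis 16, 5 and 18 are consistent with the target. Phenol 16 enters the key step as a sodium phenoxide made with NaH in an ether solvent, so that neither a conjugate acid nor an acidic solvent is present. Aryne 13 is a transient species that 5 releases afresh in steps 6, 9 and 10; it carries one number and is entered once, at step 6 where it first forms. Compounds 1, 6, 9 and 19 are taken to be catalogue chemicals.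

## Structural features

The target 24 is a linear chain of seven benzene rings A to G held together only by six diaryl ether oxygens; it has no stereocentre, no ring fusion and no carbon–carbon bond between rings, and it carries eighteen free phenolic hydroxyls. Rings B, D and F are 1,4-dioxygenated with hydroxyls on C3 and C5, so the oxygen on C4 lies between two ortho oxygens while the oxygen on C1 lies between two C–H; ring A is a 2,4,6-trihydroxyphenoxy group and ring G a 3,4,5-trihydroxyphenyl group. Rings C and E are pentaoxygenated: C1 (next to the only C–H, C6) and C2 (next to the C3 oxygen) carry neighbouring aryloxy groups, and C3 to C5 carry hydroxyls. As a result each of the six ether bonds has at least one partner carbon with two ortho substituents, and the ether carbons C C2 and E C2 sit between an aryloxy and an oxygen substituent. The free polyphenol is the fragile feature: the pyrogallol rings (C, E, G) and the hydroxyhydroquinone-type rings are oxidised by air once deprotonated, so the oxygens travel as methyl ethers until the last step. Every aromatic C–H of the protected chain lies between two oxygens and all are chemically alike, so a halogen or a metal cannot be placed selectively on an assembled oligomer; the position of each new ether must be fixed in the bond-forming event itself. The key step uses the fact that E C1 and E C2 are the two carbons of the triple bond of 13: the C3 methoxy group sends the ring D phenoxide oxygen to C1 and leaves a carbanion on C2, which becomes the C–I bond that is later turned into the ether to ring F.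

## Logic of the disconnections

24 from 23. The eighteen O–H bonds of 24 are traced back to eighteen O–CH3 bonds. Methyl is the smallest oxygen mask, keeps the surroundings of every ether as open as possible and is already present in cheap building blocks. The gain is that every compound before the last step is a neutral, air-stable ether. The demand is one exhaustive Lewis-acid dealkylation that spares the six diaryl ethers, followed by an oxygen-free isolation.

23 from 18 and 22. The bond from E C2 to the oxygen on F C1 is cut, and the oxygen stays on ring F. That oxygen has two ortho hydrogens, so the crowding is confined to one partner, and the cut divides the chain into a five-ring and a two-ring piece. The forward step must be a copper-catalysed etherification of an aryl iodide flanked by an aryloxy and a methoxy group.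

18 from 16 and 5. Two bonds on neighbouring carbons of ring E are cut at once: the bond from the ring D oxygen to E C1 and the C–I bond on E C2. Read backwards, 13 is taken out from between 17 and an iodine donor. The cut is made here because the D oxygen lies between two methoxy groups and is a poor partner for metal-catalysed coupling, whereas towards an aryne it needs no catalyst. The gain is a whole ring, with the positions of both new substituents fixed. The demand is an aryl anion that meets iodine before it meets a proton, hence 17 is made beforehand with a hydride.

22 from 20, and 20 from 19 and 5. The C1–OH bond of ring F in 22 is traced to a C–CHO bond in 20 (Baeyer–Villiger retron), so a formyl group serves as a masked hydroxyl and no protecting group is needed. 20 is then cut at the bond from the ring F C4 oxygen to G C1; 13 is taken up by the hindered phenoxide of 19, with a proton in place of iodine. The demand is that the aryne prefers the phenoxide to the aldehyde.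

16 from 15, and 15 from 14 and 8. The free hydroxyl on D C4 is traced to a benzyl ether, removable by hydrogenolysis once no iodine is left in the molecule. 15 is cut at the bond from C C2 to the oxygen on D C1, again with the oxygen on the unhindered carbon, giving 14 and 8. The demand is the same as for 23.

14 from 11 and 5. This is the same two-bond cut as for 18, one ring earlier: ring C is removed as 13 from between 12 and iodine. It rehearses the key step on a much smaller substrate and lets one aryne precursor serve rings C, E and G.

11 from 10, and 10 from 9 and 8. After the debenzylation retron, the bond from A C1 to oxygen is cut with the oxygen left on B C1. Ring A is taken as the electrophile because its ether carbon lies between two methoxy groups and a phenol there would be the hindered partner. Both pieces are single rings.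

8 from 6. The hydroxyl of 8 is traced to the formyl group of 6 through 7; the differentiation of the two oxygens of a 2,6-dimethoxyhydroquinone is thereby bought and not made.

5 from 2, and 2 from 1. The C–Si bond and the triflate of 5 go back, through an oxygen-to-carbon silyl shift (3 to 4), to the C–Br bond and the hydroxyl of 2, and the bromine to an ortho C–H of 1. The two ortho positions of 1 are equivalent, so no regiochemical question arises.

## Other disconnections considered

Alternative 1: The cut lies inside ring E, at the bond E C5–C6, so that E is built from a four-carbon and a two-carbon piece.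
- Forward key step: the α-metalated aryl vinyl ether A3 (ring D with a vinyloxy group on C4) adds to dimethyl squarate A4, and the tertiary alkoxide is capped as a methoxymethyl ether to give cyclobutenone A2. Heating A2 opens the four-membered ring to a dienylketene, which closes by a six-electron electrocyclisation and tautomerises to the D–E dimer A1 (Moore rearrangement).
- In its favour: the five oxygens of ring E are placed without regiochemical ambiguity and in three different states (free OH on C5, MOM on C2, methyl on C3 and C4). The crowded ring D oxygen is joined to carbon by a simple O-vinylation. The key step is thermal and neutral and needs neither fluoride nor a proton-free medium. In oxygen differentiation and in indifference to stray protons it is the equal or the better of the chosen plan.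
- Against it here: A1 is only a two-ring compound, and E C2 ends up bearing an oxygen, not a halide. The next ether (E C2–O–F C1) would then have to be made from a phenol flanked on both sides, the kind of nucleophile the chosen plan keeps out of its copper steps. Metalation of A3 at the vinyl α-carbon must compete with the two ring C–H of D, each between two oxygens. Ring C would need the whole sequence a second time.
- Comparison: structurally both plans deliver ring E with the D oxygen on C1 and a handle on C2. Mechanistically a pericyclic cascade stands against a polar three-component addition, and the cascade is the less moisture-sensitive. In step economy the alternative spends about five or six steps per pentaoxygenated ring (vinyl ether, addition, capping, thermolysis, methylation, MOM removal) where the chosen plan spends one.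

Alternative 2: The cut is the ether bond from C C2 to the ring D oxygen, made inside a temporary ring.
- Forward key step: a carboxyl on D C2 is first esterified with a hydroxyl on C C3 to give iodo depside A6. CuI with Cs2CO3 then closes the seven-membered lactone-ether ring of depsidone A5 by intramolecular Ullmann etherification. Lactone opening, protodecarboxylation of the resulting 2,6-dioxygenated benzoic acid and methylation of C C3–OH would erase the tether.
- In its favour: the coupling at the most crowded carbon of the chain becomes intramolecular, and copper-mediated closure to depsidones is well established. On this one point it is better than the intermolecular copper couplings of steps 7 and 12. The endgame, one global demethylation, is equal.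
- Against it here: A6 needs an ester between a benzoic acid and a phenol that each have two ortho substituents, a demanding bond in itself. Ring D must carry a carboxyl and ring C a free hydroxyl distinguished from its methoxy neighbours, which costs steps in both halves. Three further operations follow the closure on a seven-ring substrate. The tether does nothing for the ethers whose oxygen lies between two methoxy groups (on B C4, D C4 and F C4), which A6 must already contain.
- Comparison: structurally it needs more pre-functionalisation for the same bond. Mechanistically it is the same copper catalysis with an entropic advantage. In step economy it is at least five or six steps longer than steps 7 and 8 together.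

Alternative 3: The cut removes ring D altogether: bonds D C2–C3 and D C1–C6 are new, and D C3–C4 is broken and re-formed.
- Forward key step: Danheiser benzannulation of ethynyl ether A8 (on the C C2 oxygen of an A–B–C trimer) with 3-ethoxy-4-aryloxycyclobutenone A9 (on the E C1 oxygen of an E–F–G trimer). A9 opens in a four-electron process to a vinylketene, which undergoes regioselective [2+2] cycloaddition with the ynol ether; a second ring opening, six-electron closure and tautomerisation give heptamer A7.
- In its favour: it is the most convergent of the plans (three plus three rings joined while the seventh is created), which is better than the chosen plan. Both crowded oxygens on ring D arrive already attached to the reacting carbons, so neither needs an arene–oxygen coupling. No metal is involved. The free hydroxyl and the ethyl ether of A7 both fall in the final dealkylation, so the endgame is equal.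
- Against it here: A8 is a terminal aryloxyacetylene on a hindered oxygen, a class sensitive to heat and acid. A9 is a vinylogous ester whose ring opening needs more forcing conditions and whose vinylketene is a weaker electrophile than usual, while an aryl ynol ether is a weaker ketenophile than an alkyl one. The phenol of A7 can be acylated by ketene intermediates. A8 and A9 each still contain a pentaoxygenated ring with two neighbouring ether oxygens (C and E), which would need a solution of the chosen kind anyway.
- Comparison: structurally it is excellent for ring D and silent on rings C and E. Mechanistically a four-stage pericyclic cascade with two electronically mismatched partners stands against a polar addition with close analogy. In step economy the coupling saves steps and the two partners cost them back (about four steps from each trimer phenol), so the totals are likely similar.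

Key step: step 9

## Route

Step 1
Reactants: 1 3,4,5-trimethoxyphenol
Product: 2 2-bromo-3,4,5-trimethoxyphenol
Conditions: NBS (1.0 equiv), CH2Cl2, −78 to 0 °C, dark
Reagents that add atoms: N-bromosuccinimide, O=C1CCC(=O)N1Br
Why: Electrophilic aromatic bromination; the two positions ortho to the hydroxyl are equivalent and the most activated (ortho to OH, para to a methoxy group), and one equivalent of NBS at low temperature should stop at the monobromide without oxidising the ring to a quinone.

Step 2
Reactants: 2 2-bromo-3,4,5-trimethoxyphenol
Product: 5 3,4,5-trimethoxy-2-(trimethylsilyl)phenyl trifluoromethanesulfonate, via aryl trimethylsilyl ether 3 (not isolated), via lithium 2-silylphenoxide 4 (not isolated)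
Conditions: HMDS, THF, 70 °C, then evaporation; n-BuLi, THF, −100 °C; Tf2O, −100 °C to rt
Reagents that add atoms: hexamethyldisilazane, C[Si](C)(C)N[Si](C)(C)C; trifluoromethanesulfonic anhydride, O=S(=O)(OS(=O)(=O)C(F)(F)F)C(F)(F)F
Why: O-Silylation, then bromine–lithium exchange and anionic oxygen-to-carbon silyl migration (retro-Brook rearrangement) give phenoxide 4, which is triflated in the same flask; this standard entry to 2-silylaryl triflates puts silicon on the carbon between the triflate and the C3 methoxy group.

Step 3
Reactants: 6 4-(benzyloxy)-3,5-dimethoxybenzaldehyde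
Product: 8 4-(benzyloxy)-3,5-dimethoxyphenol, via aryl formate 7 (not isolated)
Conditions: mCPBA, NaHCO3, CH2Cl2, 0 °C to rt; then K2CO3 (cat.), MeOH, rt
Reagents that add atoms: 3-chloroperoxybenzoic acid (mCPBA), OOC(=O)c1cccc(Cl)c1
Why: Baeyer–Villiger oxidation of an electron-rich benzaldehyde (Dakin-type): the aryl group with its para oxygen migrates in the Criegee adduct to give formate 7, which is methanolysed in the same flask; benzyl and methyl ethers are inert.

Step 4
Reactants: 9 2-iodo-1,3,5-trimethoxybenzene; 8 4-(benzyloxy)-3,5-dimethoxyphenol
Product: 10 A-B dimer benzyl ether (2-(benzyloxy)-1,3-dimethoxy-5-(2,4,6-trimethoxyphenoxy)benzene)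
Conditions: CuI (10 mol %), picolinic acid (20 mol %), K3PO4, DMSO, 90 °C, argon; 9 in excess
Reagents that add atoms: none
Why: Ullmann-type copper-catalysed diaryl ether synthesis with a picolinate ligand, a system suited to ortho-substituted partners; the nucleophile is the unhindered phenol of 8, and the cheap di-ortho-substituted iodide 9 is used in excess to offset hydrodeiodination.

Step 5
Reactants: 10 A-B dimer benzyl ether
Product: 11 A-B dimer phenol (2,6-dimethoxy-4-(2,4,6-trimethoxyphenoxy)phenol)
Conditions: H2 (1 atm), 10% Pd/C, EtOAc–MeOH, rt
Reagents that add atoms: none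
Why: Hydrogenolysis of the benzyl ether over Pd/C; diaryl and methyl ethers are untouched and no halogen is present.

Step 6
Reactants: 11 A-B dimer phenol; 5 3,4,5-trimethoxy-2-(trimethylsilyl)phenyl trifluoromethanesulfonate
Product: 14 A-B-C trimer iodide (1-[2,6-dimethoxy-4-(2,4,6-trimethoxyphenoxy)phenoxy]-2-iodo-3,4,5-trimethoxybenzene), via sodium phenoxide 12 (not isolated), via 3,4,5-trimethoxybenzyne 13 (not isolated)
Conditions: NaH (1.05 equiv), DME, 0 °C to rt; then C4F9I (3 equiv), CsF (3 equiv), 18-crown-6, 5 (1.5 equiv) added over 4 h, rt, dark, argon sweep
Reagents that add atoms: nonafluoro-1-iodobutane, FC(F)(F)C(F)(F)C(F)(F)C(F)(F)I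
Why: Aryne three-component coupling in the same sense as the key step, run first on the small phenoxide: NaH gives 12 without a conjugate acid, fluoride releases 13 from 5, the oxygen of 12 adds to the aryne carbon remote from the C3 methoxy group (ring C C1) and the C2 anion takes iodine from C4F9I. Slow addition of 5 keeps the aryne concentration low, and an ether solvent in the dark avoids proton capture and photochemical perfluoroalkylation of the phenoxide.

Step 7
Reactants: 14 A-B-C trimer iodide; 8 4-(benzyloxy)-3,5-dimethoxyphenol
Product: 15 A-B-C-D tetramer benzyl ether (14 with iodine replaced by a 4-(benzyloxy)-3,5-dimethoxyphenoxy group)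
Conditions: CuI (20 mol %), picolinic acid (40 mol %), K3PO4, DMSO, 100 °C, argon; 8 in excess
Reagents that add atoms: none
Why: Ullmann-type copper-catalysed etherification between the iodide on ring C C2 and the unhindered phenol 8; the hindered ring D oxygen stays masked as its benzyl ether, so only one oxygen can couple.

Step 8
Reactants: 15 A-B-C-D tetramer benzyl ether
Product: 16 A-B-C-D tetramer phenol (free hydroxyl on ring D C4)
Conditions: H2 (1 atm), 10% Pd/C, EtOAc–MeOH, rt
Reagents that add atoms: none
Why: Hydrogenolysis of the single benzyl ether frees the ring D C4 hydroxyl; the iodine of 14 was consumed in step 7, so nothing else is reducible.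

Step 9
Reactants: 16 A-B-C-D tetramer phenol; 5 3,4,5-trimethoxy-2-(trimethylsilyl)phenyl trifluoromethanesulfonate
Product: 18 A-E pentamer iodide (ring D C4 oxygen of 16 bound to C1 of a 2-iodo-3,4,5-trimethoxyphenyl ring E), via sodium phenoxide 17 (not isolated)
Conditions: NaH (1.05 equiv), DME, 0 °C to rt; then C4F9I (3 equiv), CsF (3 equiv), 18-crown-6, 5 (1.5 equiv) added over 6 h, rt, dark, argon sweep
Reagents that add atoms: nonafluoro-1-iodobutane, FC(F)(F)C(F)(F)C(F)(F)C(F)(F)I
Why: This is a three-component 1,2-difunctionalisation of an aryne; the closest known reaction types are the metal-free O-arylation of phenols by arynes from 2-silylaryl triflates and the iodination of the resulting aryl anion by a perfluoroalkyl iodide. Desilylation of 5 by fluoride with loss of triflate generates 13 afresh in this flask, exactly as in step 6, the strained triple bond joining the carbons that become E C1 and E C2. The C3 methoxy group next to E C2 polarises and bends the triple bond so that E C1 is the more electrophilic carbon, and it is also the less crowded one because its other neighbour is C6–H; the oxygen of 17 therefore adds at C1 and the charge develops on C2, where the C–O dipoles of both neighbours stabilise it. Because 17 was made with NaH and the medium is DME, no acid stronger than the solvent is present, and the aryl anion should take iodine from C4F9I by halogenophilic attack faster than it finds a proton or a second aryne. The perfluorobutyl anion left behind is expected to lose fluoride and leave as gaseous octafluorobut-1-ene, which the argon sweep removes. No ring is closed and no stereocentre is formed. The step needs regioselectivity (oxygen to C1, iodine to C2), secured by the C3 methoxy group, and chemoselectivity for iodine over proton, secured by the conjugate-acid-free phenoxide, slow addition of 5 and an excess of the iodine donor in the dark.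

Step 10
Reactants: 19 syringaldehyde (4-hydroxy-3,5-dimethoxybenzaldehyde); 5 3,4,5-trimethoxy-2-(trimethylsilyl)phenyl trifluoromethanesulfonate
Product: 20 3,5-dimethoxy-4-(3,4,5-trimethoxyphenoxy)benzaldehyde
Conditions: CsF (3 equiv), MeCN, rt; 5 (1.3 equiv)
Reagents that add atoms: none
Why: O-Arylation of a phenol by an aryne with proton capture: CsF deprotonates 19 and releases 13 from 5 once more, the hindered phenoxide adds without a metal to the aryne carbon remote from the C3 methoxy group, and the aryl anion is protonated by further phenol; the para-formyl group is a masked hydroxyl and reacts with the aryne more slowly than the phenoxide does.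

Step 11
Reactants: 20 3,5-dimethoxy-4-(3,4,5-trimethoxyphenoxy)benzaldehyde
Product: 22 F-G dimer phenol (3,5-dimethoxy-4-(3,4,5-trimethoxyphenoxy)phenol), via aryl formate 21 (not isolated)
Conditions: mCPBA, NaHCO3, CH2Cl2, 0 °C to rt; then K2CO3 (cat.), MeOH, rt
Reagents that add atoms: 3-chloroperoxybenzoic acid (mCPBA), OOC(=O)c1cccc(Cl)c1
Why: Baeyer–Villiger oxidation as in step 3: the 4-aryloxy-3,5-dimethoxyphenyl group migrates, and methanolysis of formate 21 unveils the unhindered hydroxyl on ring F C1.

Step 12
Reactants: 18 A-E pentamer iodide; 22 F-G dimer phenol
Product: 23 heptamer octadecamethyl ether (all eighteen hydroxyls of the target as methyl ethers)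
Conditions: CuI (30 mol %), picolinic acid (60 mol %), K3PO4, DMSO, 110 °C, argon; 22 in excess
Reagents that add atoms: none
Why: Ullmann-type copper-catalysed diaryl ether synthesis forming the bond from ring E C2 to the ring F oxygen; the phenol of 22 has two ortho hydrogens, so the crowding lies only on the iodide side, the case that picolinate-ligated copper tolerates best.

Step 13
Reactants: 23 heptamer octadecamethyl ether
Product: 24 target CNP0292517.0 (free heptamer, eighteen hydroxyls)
Conditions: BBr3 (about 3 equiv per OMe), CH2Cl2, −78 °C to rt; MeOH quench and co-evaporation; Sephadex LH-20 or reversed-phase chromatography, acidified eluent, argon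
Reagents that add atoms: none
Why: Lewis-acid cleavage of all eighteen aryl methyl ethers (bromide attacks the methyl group of each O–B adduct); diaryl ether bonds are not cleaved and boron leaves as B(OMe)3 on methanol quench. Work-up and purification are kept acidic and oxygen-free because the pyrogallol and hydroxyhydroquinone rings oxidise in air above neutral pH.

## Compound list

1 | 3,4,5-trimethoxyphenol | COc1cc(O)cc(OC)c1OC | starting material
2 | 2-bromo-3,4,5-trimethoxyphenol | COc1cc(O)c(Br)c(OC)c1OC | intermediate
3 | (2-bromo-3,4,5-trimethoxyphenoxy)trimethylsilane | COc1cc(O[Si](C)(C)C)c(Br)c(OC)c1OC | intermediate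
4 | lithium 3,4,5-trimethoxy-2-(trimethylsilyl)phenoxide | [Li+].[O-]c1cc(OC)c(OC)c(OC)c1[Si](C)(C)C | intermediate
5 | 3,4,5-trimethoxy-2-(trimethylsilyl)phenyl trifluoromethanesulfonate | COc1cc(OS(=O)(=O)C(F)(F)F)c([Si](C)(C)C)c(OC)c1OC | intermediate
6 | 4-(benzyloxy)-3,5-dimethoxybenzaldehyde | COc1cc(C=O)cc(OC)c1OCc1ccccc1 | starting material
7 | 4-(benzyloxy)-3,5-dimethoxyphenyl formate | COc1cc(OC=O)cc(OC)c1OCc1ccccc1 | intermediate
8 | 4-(benzyloxy)-3,5-dimethoxyphenol | COc1cc(O)cc(OC)c1OCc1ccccc1 | intermediate
9 | 2-iodo-1,3,5-trimethoxybenzene | COc1cc(OC)c(I)c(OC)c1 | starting material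
10 | A-B dimer benzyl ether, 2-(benzyloxy)-1,3-dimethoxy-5-(2,4,6-trimethoxyphenoxy)benzene | COc1cc(OC)c(Oc2cc(OC)c(OCc3ccccc3)c(OC)c2)c(OC)c1 | intermediate
11 | A-B dimer phenol, 2,6-dimethoxy-4-(2,4,6-trimethoxyphenoxy)phenol | COc1cc(OC)c(Oc2cc(OC)c(O)c(OC)c2)c(OC)c1 | intermediate
12 | sodium 2,6-dimethoxy-4-(2,4,6-trimethoxyphenoxy)phenoxide | COc1cc(OC)c(Oc2cc(OC)c([O-])c(OC)c2)c(OC)c1.[Na+] | intermediate
13 | 3,4,5-trimethoxybenzyne (1,2-didehydro-3,4,5-trimethoxybenzene) | COC1=C(OC)C(OC)=CC#C1 | intermediate
14 | A-B-C trimer iodide, 1-[2,6-dimethoxy-4-(2,4,6-trimethoxyphenoxy)phenoxy]-2-iodo-3,4,5-trimethoxybenzene | COc1cc(OC)c(Oc2cc(OC)c(Oc3cc(OC)c(OC)c(OC)c3I)c(OC)c2)c(OC)c1 | intermediate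
15 | A-B-C-D tetramer benzyl ether (benzyl on ring D C4 oxygen) | COc1cc(OC)c(Oc2cc(OC)c(Oc3cc(OC)c(OC)c(OC)c3Oc3cc(OC)c(OCc4ccccc4)c(OC)c3)c(OC)c2)c(OC)c1 | intermediate
16 | A-B-C-D tetramer phenol (free OH on ring D C4) | COc1cc(OC)c(Oc2cc(OC)c(Oc3cc(OC)c(OC)c(OC)c3Oc3cc(OC)c(O)c(OC)c3)c(OC)c2)c(OC)c1 | intermediate
17 | sodium phenoxide of the A-B-C-D tetramer | COc1cc(OC)c(Oc2cc(OC)c(Oc3cc(OC)c(OC)c(OC)c3Oc3cc(OC)c([O-])c(OC)c3)c(OC)c2)c(OC)c1.[Na+] | intermediate
18 | A-E pentamer iodide (iodine on ring E C2) | COc1cc(OC)c(Oc2cc(OC)c(Oc3cc(OC)c(OC)c(OC)c3Oc3cc(OC)c(Oc4cc(OC)c(OC)c(OC)c4I)c(OC)c3)c(OC)c2)c(OC)c1 | intermediate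
19 | syringaldehyde, 4-hydroxy-3,5-dimethoxybenzaldehyde | COc1cc(C=O)cc(OC)c1O | starting material
20 | 3,5-dimethoxy-4-(3,4,5-trimethoxyphenoxy)benzaldehyde | COc1cc(C=O)cc(OC)c1Oc1cc(OC)c(OC)c(OC)c1 | intermediate
21 | 3,5-dimethoxy-4-(3,4,5-trimethoxyphenoxy)phenyl formate | COc1cc(OC=O)cc(OC)c1Oc1cc(OC)c(OC)c(OC)c1 | intermediate
22 | F-G dimer phenol, 3,5-dimethoxy-4-(3,4,5-trimethoxyphenoxy)phenol | COc1cc(O)cc(OC)c1Oc1cc(OC)c(OC)c(OC)c1 | intermediate
23 | heptamer octadecamethyl ether | COc1cc(OC)c(Oc2cc(OC)c(Oc3cc(OC)c(OC)c(OC)c3Oc3cc(OC)c(Oc4cc(OC)c(OC)c(OC)c4Oc4cc(OC)c(Oc5cc(OC)c(OC)c(OC)c5)c(OC)c4)c(OC)c3)c(OC)c2)c(OC)c1 | intermediate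
24 | CNP0292517.0, free heptamer | Oc1cc(O)c(Oc2cc(O)c(Oc3cc(O)c(O)c(O)c3Oc3cc(O)c(Oc4cc(O)c(O)c(O)c4Oc4cc(O)c(Oc5cc(O)c(O)c(O)c5)c(O)c4)c(O)c3)c(O)c2)c(O)c1 | target

## Step count and least certain steps

Total steps: 13. Longest linear sequence: 9 steps (steps 3, 4, 5, 6, 7, 8, 9, 12, 13; from 6 to 24).

Step 9 (key step). The most likely failure is capture of the aryl anion by a proton before iodine transfer. The proton could come from residual moisture, from C–H bonds of the crown ether or solvent, or from translocation of the anion to one of the equally acidic ring C–H sites of a second molecule. The resulting E C2–H cannot be told from the other ring hydrogens afterwards. A second risk is loss of phenoxide by addition to the perfluoroalkene that the iodine donor leaves behind. The fallback puts the halogen into the electrophile and forms only the C–O bond, by metal-free O-arylation with a diaryliodonium salt. It sets out from 16 and returns at 23. Commercial 5-iodo-1,2,3-trimethoxybenzene is brominated next to iodine (NBS, MeCN) to give 2-bromo-1-iodo-3,4,5-trimethoxybenzene F1. mCPBA and TsOH·H2O oxidise F1 to 2-bromo-1-[hydroxy(tosyloxy)iodo]-3,4,5-trimethoxybenzene F2, which arylates 1,3,5-trimethoxybenzene in the same flask to give (2-bromo-3,4,5-trimethoxyphenyl)(2,4,6-trimethoxyphenyl)iodonium tosylate F3. Phenoxide 17 (from 16 and NaH in THF) attacks the trivalent iodine of F3, and ligand coupling transfers the less electron-rich, ortho-substituted aryl group to oxygen; this gives the A-E pentamer bromide F4 and releases 9. Copper-catalysed coupling of F4 with 22 (conditions of step 12, 120 °C) rejoins the route at 23.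

Step 6. The same processes threaten this first aryne round (proton capture in place of iodine capture, phenoxide loss to the perfluoroalkene), and it is the test for step 9. The fallback sets out from 11 and returns at 15. Phenoxide 12 (from 11 and NaH) is arylated with the iodonium tosylate F3 described above to give the A-B-C trimer bromide F5, which is coupled with 8 under the copper conditions of step 7 to give 15.

Step 12. C–O bond formation at copper may be slow because the iodide carbon is flanked by an aryloxy and a methoxy group, so that hydrodeiodination of 18 and oxidative loss of 22 take over. The fallback reverses the roles of the partners and uses an aryne once more. It sets out from 18 and 22 and returns at 23. Iodide 18 is hydroxylated (Pd2(dba)3, 2-di-tert-butylphosphino-2',4',6'-triisopropylbiphenyl, KOH, dioxane–H2O, 100 °C) to the A-E pentamer phenol F6, with its hydroxyl on ring E C2. Phenol 22 is brominated ortho to the hydroxyl (NBS, CH2Cl2, −78 °C) to give 2-bromo-3,5-dimethoxy-4-(3,4,5-trimethoxyphenoxy)phenol F7. F7 is taken through the sequence of step 2, by way of its trimethylsilyl ether F8 and the lithium 2-silylphenoxide F9, to 3,5-dimethoxy-4-(3,4,5-trimethoxyphenoxy)-2-(trimethylsilyl)phenyl trifluoromethanesulfonate F10. CsF in MeCN then releases 3,5-dimethoxy-4-(3,4,5-trimethoxyphenoxy)benzyne F11 in the presence of F6; the hindered oxygen of F6 adds to the aryne carbon remote from the methoxy group, with proton capture, to give 23.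

Step 13. Cleavage may stop short because partly demethylated borates precipitate from CH2Cl2, and the free polyphenol may oxidise in air during work-up and chromatography. The fallback isolates the product as a stable derivative and then releases it. It sets out from 23 and returns at 24. After the BBr3 treatment and methanol quench, the crude product is acetylated without isolation (Ac2O, pyridine, DMAP) to the heptamer octadecaacetate F12, a neutral, air-stable compound that can be purified on silica. Acid methanolysis under argon (HCl in MeOH, from AcCl) then frees 24 with only volatile by-products.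

Further compounds
F1 | step 9 | 2-bromo-1-iodo-3,4,5-trimethoxybenzene | COc1cc(I)c(Br)c(OC)c1OC
F2 | step 9 | 2-bromo-1-[hydroxy(tosyloxy)iodo]-3,4,5-trimethoxybenzene | COc1cc(I(O)OS(=O)(=O)c2ccc(C)cc2)c(Br)c(OC)c1OC
F3 | step 9 | (2-bromo-3,4,5-trimethoxyphenyl)(2,4,6-trimethoxyphenyl)iodonium 4-methylbenzenesulfonate | COc1cc(OC)c([I+]c2cc(OC)c(OC)c(OC)c2Br)c(OC)c1.Cc1ccc(S(=O)(=O)[O-])cc1
F4 | step 9 | A-E pentamer bromide (bromine on ring E C2) | COc1cc(OC)c(Oc2cc(OC)c(Oc3cc(OC)c(OC)c(OC)c3Oc3cc(OC)c(Oc4cc(OC)c(OC)c(OC)c4Br)c(OC)c3)c(OC)c2)c(OC)c1
F5 | step 6 | A-B-C trimer bromide (bromine on ring C C2) | COc1cc(OC)c(Oc2cc(OC)c(Oc3cc(OC)c(OC)c(OC)c3Br)c(OC)c2)c(OC)c1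
F6 | step 12 | A-E pentamer phenol (hydroxyl on ring E C2) | COc1cc(OC)c(Oc2cc(OC)c(Oc3cc(OC)c(OC)c(OC)c3Oc3cc(OC)c(Oc4cc(OC)c(OC)c(OC)c4O)c(OC)c3)c(OC)c2)c(OC)c1
F7 | step 12 | 2-bromo-3,5-dimethoxy-4-(3,4,5-trimethoxyphenoxy)phenol | COc1cc(O)c(Br)c(OC)c1Oc1cc(OC)c(OC)c(OC)c1
F8 | step 12 | [2-bromo-3,5-dimethoxy-4-(3,4,5-trimethoxyphenoxy)phenoxy]trimethylsilane | COc1cc(O[Si](C)(C)C)c(Br)c(OC)c1Oc1cc(OC)c(OC)c(OC)c1
F9 | step 12 | lithium 3,5-dimethoxy-4-(3,4,5-trimethoxyphenoxy)-2-(trimethylsilyl)phenoxide | [Li+].[O-]c1cc(OC)c(Oc2cc(OC)c(OC)c(OC)c2)c(OC)c1[Si](C)(C)C
F10 | step 12 | 3,5-dimethoxy-4-(3,4,5-trimethoxyphenoxy)-2-(trimethylsilyl)phenyl trifluoromethanesulfonate | COc1cc(OS(=O)(=O)C(F)(F)F)c([Si](C)(C)C)c(OC)c1Oc1cc(OC)c(OC)c(OC)c1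
F11 | step 12 | 3,5-dimethoxy-4-(3,4,5-trimethoxyphenoxy)benzyne | COC1=C(Oc2cc(OC)c(OC)c(OC)c2)C(OC)=CC#C1
F12 | step 13 | heptamer octadecaacetate | CC(=O)Oc1cc(OC(C)=O)c(Oc2cc(OC(C)=O)c(Oc3cc(OC(C)=O)c(OC(C)=O)c(OC(C)=O)c3Oc3cc(OC(C)=O)c(Oc4cc(OC(C)=O)c(OC(C)=O)c(OC(C)=O)c4Oc4cc(OC(C)=O)c(Oc5cc(OC(C)=O)c(OC(C)=O)c(OC(C)=O)c5)c(OC(C)=O)c4)c(OC(C)=O)c3)c(OC(C)=O)c2)c(OC(C)=O)c1
A1 | alternative 1 | D-E dimer, 5-[4-(benzyloxy)-2,6-dimethoxyphenoxy]-2,3-dimethoxy-4-(methoxymethoxy)phenol | COCOc1c(OC)c(OC)c(O)cc1Oc1c(OC)cc(OCc2ccccc2)cc1OC
A2 | alternative 1 | 4-{1-[4-(benzyloxy)-2,6-dimethoxyphenoxy]ethenyl}-2,3-dimethoxy-4-(methoxymethoxy)cyclobut-2-en-1-one (racemic) | COCOC1(C(=C)Oc2c(OC)cc(OCc3ccccc3)cc2OC)C(OC)=C(OC)C1=O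
A3 | alternative 1 | 5-(benzyloxy)-2-(ethenyloxy)-1,3-dimethoxybenzene | C=COc1c(OC)cc(OCc2ccccc2)cc1OC
A4 | alternative 1 | dimethyl squarate, 3,4-dimethoxycyclobut-3-ene-1,2-dione | COC1=C(OC)C(=O)C1=O
A5 | alternative 2 | heptamer depsidone bridging rings C and D | COc1cc(OC)c(Oc2cc(OC)c(Oc3cc(OC)c(OC)c4OC(=O)c5c(Oc34)cc(OC)c(Oc6cc(OC)c(OC)c(OC)c6Oc6cc(OC)c(Oc7cc(OC)c(OC)c(OC)c7)c(OC)c6)c5OC)c(OC)c2)c(OC)c1
A6 | alternative 2 | iodo depside (ester from ring D C2 carboxyl to ring C C3 oxygen, free OH on D C1, iodine on C C2) | COc1cc(OC)c(Oc2cc(OC)c(Oc3cc(OC)c(OC)c(OC(=O)c4c(O)cc(OC)c(Oc5cc(OC)c(OC)c(OC)c5Oc5cc(OC)c(Oc6cc(OC)c(OC)c(OC)c6)c(OC)c5)c4OC)c3I)c(OC)c2)c(OC)c1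
A7 | alternative 3 | heptamer with ring D C3-OH free and ring D C5-OEt | COc1cc(OC)c(Oc2cc(OC)c(Oc3cc(OC)c(OC)c(OC)c3Oc3cc(O)c(Oc4cc(OC)c(OC)c(OC)c4Oc4cc(OC)c(Oc5cc(OC)c(OC)c(OC)c5)c(OC)c4)c(OCC)c3)c(OC)c2)c(OC)c1
A8 | alternative 3 | A-B-C trimer ethynyl ether (ethynyloxy on ring C C2) | COc1cc(OC)c(Oc2cc(OC)c(Oc3cc(OC)c(OC)c(OC)c3OC#C)c(OC)c2)c(OC)c1
A9 | alternative 3 | 3-ethoxy-4-aryloxycyclobut-2-en-1-one on the ring E C1 oxygen of the E-F-G trimer (racemic) | CCOC1=CC(=O)C1Oc1cc(OC)c(OC)c(OC)c1Oc1cc(OC)c(Oc2cc(OC)c(OC)c(OC)c2)c(OC)c1
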